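**Retrosynthetic overview**
- Target 26 ← triol depsidone 24 + 3-methylbut-2-enoic acid 25: the dimethylpyranone ring is annulated last onto the only free carbon of ring B. 24 ← global deprotection of 23.
- Feature: in ring A the formyl carbon (on C3) and the diaryl ether oxygen (on C2) sit on neighbouring carbons, between the phenol carbon C4 and the lactone-bearing carbon C1. This is the pattern left when a 3-alkoxyaryne (C2≡C3) takes up O, then C.
- 23 ← 18: the aryne is tethered through the depside ester to a ring B phenoxide; one operation forms the aryl C–O bond (seven-membered dioxepinone ring) and the aryl C–CHO bond.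
- 18 ← acid 7 + hydroxy aldehyde 14: the formyl group of 14 is a latent phenol, unmasked by Baeyer–Villiger oxidation only after the ester is in place, so the acyl group sits on the correct catechol oxygen.
- 7 ← orcinol 1; 14 ← 4-methylcatechol 8. Ring order: rings A and B are bought, the dioxepinone ring closes in step 12, the pyranone ring in step 14.

Key step: step 12

Remark: the target has no stereocentre; iodination of orcinol under bicarbonate is assumed to occur between the two hydroxyls, as it does with resorcinol.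

**Route**

Step 1
Reactants: 1 orcinol
Product: 2 2-iodo-5-methylbenzene-1,3-diol
Conditions: I2, NaHCO3, THF/H2O, 0 °C
Reagents that add atoms: iodine, [I][I]
Why: Electrophilic aromatic iodination of the resorcinol monoanion, which under bicarbonate should occur at the carbon between the two hydroxyls.

Step 2
Reactants: 2 2-iodo-5-methylbenzene-1,3-diol
Product: 4 2,4-dihydroxy-3-iodo-6-methylbenzaldehyde, via iminium chloride 3 (not isolated)
Conditions: POCl3, DMF, MeCN, 0 °C to rt; then H2O, 50 °C
Reagents that add atoms: N,N-dimethylformamide, CN(C)C=O; water, O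
Why: Vilsmeier–Haack formylation of a resorcinol; the two free ring carbons are equivalent, so only one aldehyde can form.

Step 3
Reactants: 4 2,4-dihydroxy-3-iodo-6-methylbenzaldehyde
Product: 5 4-(benzyloxy)-2-hydroxy-3-iodo-6-methylbenzaldehyde
Conditions: BnBr, KHCO3, DMF, 40 °C
Reagents that add atoms: benzyl bromide, BrCc1ccccc1
Why: Williamson etherification; the hydroxyl para to the formyl group reacts because the ortho hydroxyl is hydrogen-bonded to the carbonyl and is not alkylated under bicarbonate.

Step 4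
Reactants: 5 4-(benzyloxy)-2-hydroxy-3-iodo-6-methylbenzaldehyde
Product: 6 3-(benzyloxy)-6-formyl-2-iodo-5-methylphenyl 4-chlorobenzenesulfonate
Conditions: 4-ClC6H4SO2Cl, Et3N, DMAP (cat.), CH2Cl2, 0 °C to rt
Reagents that add atoms: 4-chlorobenzenesulfonyl chloride, O=S(=O)(Cl)c1ccc(Cl)cc1
Why: O-sulfonylation of the remaining phenol under nucleophilic catalysis, which places the leaving group next to the iodide.

Step 5
Reactants: 6 3-(benzyloxy)-6-formyl-2-iodo-5-methylphenyl 4-chlorobenzenesulfonate
Product: 7 4-(benzyloxy)-2-[(4-chlorophenyl)sulfonyloxy]-3-iodo-6-methylbenzoic acid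
Conditions: NaClO2, NaH2PO4, 2-methyl-2-butene, t-BuOH/THF/H2O, rt
Reagents that add atoms: sodium chlorite, [Na+].[O-]Cl=O
Why: Pinnick oxidation of the aldehyde gives the acid under weakly acidic conditions that leave the aryl sulfonate, the iodide and the benzyl ether untouched, so no ester hydrolysis is needed after sulfonylation.

Step 6
Reactants: 8 4-methylcatechol
Product: 9 2,2,5-trimethyl-1,3-benzodioxole
Conditions: 2,2-dimethoxypropane, TsOH·H2O (cat.), toluene, reflux with removal of MeOH
Reagents that add atoms: 2,2-dimethoxypropane, COC(C)(C)OC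
Why: Acid-catalysed transketalisation of a catechol to its acetonide.

Step 7
Reactants: 9 2,2,5-trimethyl-1,3-benzodioxole
Product: 10 5-bromo-2,2,6-trimethyl-1,3-benzodioxole
Conditions: NBS, MeCN, 0 °C to rt
Reagents that add atoms: N-bromosuccinimide, O=C1CCC(=O)N1Br
Why: Electrophilic aromatic bromination at the carbon para to a ring oxygen and ortho to the methyl group, the most activated free position.

Step 8
Reactants: 10 5-bromo-2,2,6-trimethyl-1,3-benzodioxole
Product: 13 2,2,6-trimethyl-1,3-benzodioxol-5-ol, via aryllithium 11 (not isolated), via dimethyl arylboronate 12 (not isolated)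
Conditions: n-BuLi, THF, −78 °C; B(OMe)3, −78 °C to rt; then H2O2, AcOH, 0 °C to rt
Reagents that add atoms: hydrogen peroxide, OO
Why: Bromine–lithium exchange, borylation and oxidation of the arylboronate replace bromine by hydroxyl at the same carbon.

Step 9
Reactants: 13 2,2,6-trimethyl-1,3-benzodioxol-5-ol
Product: 14 5-hydroxy-2,2,6-trimethyl-1,3-benzodioxole-4-carbaldehyde
Conditions: MgCl2, Et3N, (CH2O)n, MeCN, reflux
Reagents that add atoms: formaldehyde (from paraformaldehyde), C=O
Why: Magnesium-phenoxide-directed ortho-formylation (hydroxymethylation, then hydride transfer to a second formaldehyde); only one ortho carbon is free.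

Step 10
Reactants: 7 4-(benzyloxy)-2-[(4-chlorophenyl)sulfonyloxy]-3-iodo-6-methylbenzoic acid; 14 5-hydroxy-2,2,6-trimethyl-1,3-benzodioxole-4-carbaldehyde
Product: 16 4-formyl-2,2,6-trimethyl-1,3-benzodioxol-5-yl 4-(benzyloxy)-2-[(4-chlorophenyl)sulfonyloxy]-3-iodo-6-methylbenzoate, via acid chloride 15 (not isolated)
Conditions: (COCl)2, DMF (cat.), CH2Cl2, 0 °C to rt; evaporate; then 14, Et3N, DMAP, CH2Cl2, 0 °C to rt
Reagents that add atoms: none
Why: Esterification of a phenol by an acid chloride; 14 has a single hydroxyl, so the acyl group can only go onto the oxygen next to the ring B methyl.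

Step 11
Reactants: 16 depside aldehyde
Product: 18 4-hydroxy-2,2,6-trimethyl-1,3-benzodioxol-5-yl 4-(benzyloxy)-2-[(4-chlorophenyl)sulfonyloxy]-3-iodo-6-methylbenzoate, via aryl formate 17 (not isolated)
Conditions: mCPBA, CH2Cl2, 0 °C to rt; then KHCO3, MeOH, 0 °C
Reagents that add atoms: 3-chloroperoxybenzoic acid, OOC(=O)c1cccc(Cl)c1
Why: Baeyer–Villiger oxidation of the aldehyde with aryl migration (favoured by the ortho ring oxygen) gives the formate, which mild methanolysis cleaves while the di-ortho-substituted benzoate stays in place.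

Step 12
Reactants: 18 iodo sulfonate depside phenol
Product: 23 3-(benzyloxy)-6,7-(isopropylidenedioxy)-1,9-dimethyl-11-oxo-11H-dibenzo[b,e][1,4]dioxepine-4-carbaldehyde, via magnesiated phenoxide 19 (not isolated), via aryne 20 (not isolated), via cyclised arylmagnesium 21 (not isolated), via magnesium hemiaminal 22 (not isolated)
Conditions: i-PrMgCl (2.2 equiv), THF (0.02 M), −78 °C; warm to −20 °C; then DMF (5 equiv), −20 °C to rt; 1 M HCl work-up
Reagents that add atoms: N,N-dimethylformamide, CN(C)C=O
Why: Proposed new method: the first equivalent of i-PrMgCl turns the phenol into its magnesium phenoxide and the second exchanges the iodine at the ring A carbon between the benzyloxy and sulfonyloxy groups (19); on warming, loss of magnesium 4-chlorobenzenesulfonate gives the 3-benzyloxyaryne 20, the tethered phenoxide adds to the aryne carbon next to the ester-bearing carbon (21), and the new arylmagnesium adds to DMF (22), whose hemiaminal collapses to the aldehyde on acidic work-up. The closest known reaction type is aryne generation from 2-iodoaryl sulfonates by iodine–magnesium exchange, with addition of magnesium thiolates or amides and electrophilic trapping of the resulting arylmagnesium; a tethered magnesium phenoxide as nucleophile has not been shown. The dioxepinone ring closes by 7-exo-dig nucleophilic addition of oxygen to the aryne in the plane of ring A, and no stereocentre is formed. The step needs oxygen at the aryne carbon remote from the benzyloxy group and carbon at the one next to it: the inductive effect of the benzyloxy oxygen places the carbanion ortho to it, and the tether allows no other mode, since the alternative would be an eight-membered ring. It also needs the acyl group to stay on its ring B oxygen, which the di-ortho-substituted benzoate and the low temperature should secure, while high dilution should hold back intermolecular capture of the aryne.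

Step 13
Reactants: 23 O-benzyl formyl depsidone acetonide
Product: 24 3,6,7-trihydroxy-1,9-dimethyl-11-oxo-11H-dibenzo[b,e][1,4]dioxepine-4-carbaldehyde
Conditions: BCl3 (excess), pentamethylbenzene, CH2Cl2, −78 to 0 °C; then H2O
Reagents that add atoms: none
Why: Lewis-acid ether cleavage: BCl3 should remove the benzyl group ortho to the formyl group through chelation and open the catechol ketal, with pentamethylbenzene taking up the benzyl cation so that ring B is not alkylated.

Step 14
Reactants: 24 triol depsidone; 25 3-methylbut-2-enoic acid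
Product: 26 target: 3,6-dihydroxy-4-formyl-1,9-dimethyl depsidone with a 2,2-dimethyl-2,3-dihydropyran-4-one ring fused at C7 (ring oxygen) and C8 (ketone carbon)
Conditions: P2O5/MeSO3H (1:10 w/w), 70 °C
Reagents that add atoms: none
Why: Friedel–Crafts acylation at the only free ring B carbon (ortho to the C7 hydroxyl) followed by oxa-Michael addition of that hydroxyl to the enone closes the 2,2-dimethylchromanone; ring A is deactivated by the formyl and lactone carbonyls.

**Compound list**
1 | orcinol (5-methylbenzene-1,3-diol) | Cc1cc(O)cc(O)c1 | starting material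
2 | 2-iodo-5-methylbenzene-1,3-diol | Cc1cc(O)c(I)c(O)c1 | intermediate
3 | N-[(2,4-dihydroxy-3-iodo-6-methylphenyl)methylidene]-N-methylmethanaminium chloride | Cc1cc(O)c(I)c(O)c1C=[N+](C)C.[Cl-] | intermediate
4 | 2,4-dihydroxy-3-iodo-6-methylbenzaldehyde | Cc1cc(O)c(I)c(O)c1C=O | intermediate
5 | 4-(benzyloxy)-2-hydroxy-3-iodo-6-methylbenzaldehyde | Cc1cc(OCc2ccccc2)c(I)c(O)c1C=O | intermediate
6 | 3-(benzyloxy)-6-formyl-2-iodo-5-methylphenyl 4-chlorobenzenesulfonate | Cc1cc(OCc2ccccc2)c(I)c(OS(=O)(=O)c2ccc(Cl)cc2)c1C=O | intermediate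
7 | 4-(benzyloxy)-2-[(4-chlorophenyl)sulfonyloxy]-3-iodo-6-methylbenzoic acid | Cc1cc(OCc2ccccc2)c(I)c(OS(=O)(=O)c2ccc(Cl)cc2)c1C(=O)O | intermediate
8 | 4-methylcatechol | Cc1ccc(O)c(O)c1 | starting material
9 | 2,2,5-trimethyl-1,3-benzodioxole | Cc1ccc2OC(C)(C)Oc2c1 | intermediate
10 | 5-bromo-2,2,6-trimethyl-1,3-benzodioxole | Cc1cc2OC(C)(C)Oc2cc1Br | intermediate
11 | (2,2,6-trimethyl-1,3-benzodioxol-5-yl)lithium | [Li]c1cc2OC(C)(C)Oc2cc1C | intermediate
12 | dimethyl (2,2,6-trimethyl-1,3-benzodioxol-5-yl)boronate | COB(OC)c1cc2OC(C)(C)Oc2cc1C | intermediate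
13 | 2,2,6-trimethyl-1,3-benzodioxol-5-ol | Cc1cc2OC(C)(C)Oc2cc1O | intermediate
14 | 5-hydroxy-2,2,6-trimethyl-1,3-benzodioxole-4-carbaldehyde | Cc1cc2OC(C)(C)Oc2c(C=O)c1O | intermediate
15 | 4-(benzyloxy)-2-[(4-chlorophenyl)sulfonyloxy]-3-iodo-6-methylbenzoyl chloride | Cc1cc(OCc2ccccc2)c(I)c(OS(=O)(=O)c2ccc(Cl)cc2)c1C(Cl)=O | intermediate
16 | 4-formyl-2,2,6-trimethyl-1,3-benzodioxol-5-yl 4-(benzyloxy)-2-[(4-chlorophenyl)sulfonyloxy]-3-iodo-6-methylbenzoate | Cc1cc(OCc2ccccc2)c(I)c(OS(=O)(=O)c2ccc(Cl)cc2)c1C(=O)Oc1c(C)cc2OC(C)(C)Oc2c1C=O | intermediate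
17 | 4-(formyloxy)-2,2,6-trimethyl-1,3-benzodioxol-5-yl 4-(benzyloxy)-2-[(4-chlorophenyl)sulfonyloxy]-3-iodo-6-methylbenzoate | Cc1cc(OCc2ccccc2)c(I)c(OS(=O)(=O)c2ccc(Cl)cc2)c1C(=O)Oc1c(C)cc2OC(C)(C)Oc2c1OC=O | intermediate
18 | 4-hydroxy-2,2,6-trimethyl-1,3-benzodioxol-5-yl 4-(benzyloxy)-2-[(4-chlorophenyl)sulfonyloxy]-3-iodo-6-methylbenzoate | Cc1cc(OCc2ccccc2)c(I)c(OS(=O)(=O)c2ccc(Cl)cc2)c1C(=O)Oc1c(C)cc2OC(C)(C)Oc2c1O | intermediate
19 | chloromagnesium phenoxide of 18 with the iodine replaced by chloromagnesium | Cc1cc(OCc2ccccc2)c([Mg]Cl)c(OS(=O)(=O)c2ccc(Cl)cc2)c1C(=O)Oc1c(C)cc2OC(C)(C)Oc2c1O[Mg]Cl | intermediate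
20 | 3-benzyloxy-5-methyl-6-(aryloxycarbonyl)benzyne carrying the ring B chloromagnesium phenoxide | CC1=C(C(=O)Oc2c(C)cc3OC(C)(C)Oc3c2O[Mg]Cl)C#CC(OCc2ccccc2)=C1 | intermediate
21 | 4-(chloromagnesio) analogue of 23 (arylmagnesium at the ring A carbon between the benzyloxy and ether oxygens) | Cc1cc(OCc2ccccc2)c([Mg]Cl)c2c1C(=O)Oc1c(C)cc3c(c1O2)OC(C)(C)O3 | intermediate
22 | chloromagnesium alkoxide of the dimethylamino hemiaminal of 23 | Cc1cc(OCc2ccccc2)c(C(O[Mg]Cl)N(C)C)c2c1C(=O)Oc1c(C)cc3c(c1O2)OC(C)(C)O3 | intermediate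
23 | 3-(benzyloxy)-6,7-(isopropylidenedioxy)-1,9-dimethyl-11-oxo-11H-dibenzo[b,e][1,4]dioxepine-4-carbaldehyde | Cc1cc(OCc2ccccc2)c(C=O)c2c1C(=O)Oc1c(C)cc3c(c1O2)OC(C)(C)O3 | intermediate
24 | 3,6,7-trihydroxy-1,9-dimethyl-11-oxo-11H-dibenzo[b,e][1,4]dioxepine-4-carbaldehyde | Cc1cc(O)c(C=O)c2c1C(=O)Oc1c(C)cc(O)c(O)c1O2 | intermediate
25 | 3-methylbut-2-enoic acid | CC(C)=CC(=O)O | starting material
26 | target (CNP0271978.0) | Cc1cc(O)c(C=O)c2c1C(=O)Oc1c(C)c3c(c(O)c1O2)OC(C)(C)CC3=O | target

**Step count**
Total: 14 steps. Longest linear sequence: 10 steps (steps 1–5 and 10–14); the ring B branch (steps 6–9) joins at step 10.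

**Steps most likely to fail**

Step 12 (proposed new method). The aryne may be captured intermolecularly or by isopropylmagnesium instead of the tethered phenoxide, or the acyl group may shift to the neighbouring phenoxide before cyclisation. The fallback closes the diaryl ether by copper-catalysed Ullmann etherification and adds the formyl group by directed magnesiation, both known reaction types. It sets out from 14 and comes back to the route at 23.
- Commercial 3-bromo-5-methylphenol is benzylated (BnBr, K2CO3, DMF) to 1-(benzyloxy)-3-bromo-5-methylbenzene F1.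
- Rieche formylation para to the benzyloxy group (Cl2CHOMe, SnCl4, CH2Cl2, −10 °C) gives 4-(benzyloxy)-2-bromo-6-methylbenzaldehyde F2, and Pinnick oxidation gives 4-(benzyloxy)-2-bromo-6-methylbenzoic acid F3.
- Esterification with 14 (DCC, DMAP, CH2Cl2) should give the bromo depside aldehyde F4.
- Baeyer–Villiger oxidation with mCPBA gives the bromo depside formate F5, and methanolysis as in step 11 gives the bromo depside phenol F6.
- CuI, N,N-dimethylglycine and Cs2CO3 in dioxane at 90 °C should close the seven-membered ring to the formyl-free O-benzyl depsidone acetonide F7.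
- TMPMgCl·LiCl in THF at −20 °C should magnesiate the ring A carbon between the benzyloxy and aryloxy oxygens to give arylmagnesium 21, which DMF converts into 23 as in step 12.

Step 14. The catechol aldehyde 24 may not survive the hot sulfonic acid medium (intermolecular condensation at the formyl group, opening of the lactone). The fallback attaches the acyl group under mild conditions and moves it to carbon in a separate step. It sets out from 24 and comes back at 26.
- 3-Methylbut-2-enoyl chloride and pyridine in CH2Cl2 should give the tris(3-methylbut-2-enoate) of 24 F8.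
- AlCl3 in 1,2-dichloroethane at 60 °C should bring about Fries rearrangement of the ring B ester next to the free ring B carbon and oxa-Michael closure of the freed phenol, giving the bis(3-methylbut-2-enoate) of the target F9.
- Mild methanolysis (KHCO3, MeOH, 0 °C) of the two remaining aryl esters gives 26.

Step 11. The Baeyer–Villiger step may proceed with hydride instead of aryl migration, or the acyl group may shift to the liberated phenoxide during formate cleavage. The fallback makes the catechol before the ester and blocks one oxygen. It sets out from 14 (and acid chloride 15) and comes back at 18.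
- Dakin oxidation of 14 (H2O2, NaOH, H2O/THF, 0 °C) gives 2,2,6-trimethyl-1,3-benzodioxole-4,5-diol F10.
- TBSCl (1 equiv) and imidazole in DMF at 0 °C should silylate the more acidic, less hindered hydroxyl next to the ring oxygen, giving 4-[(tert-butyldimethylsilyl)oxy]-2,2,6-trimethyl-1,3-benzodioxol-5-ol F11.
- Acylation of the remaining hydroxyl with 15 (pyridine, CH2Cl2) gives the silyl depside F12, and HF·pyridine in THF at 0 °C gives 18.

**Further compounds**
F1 | step 12 | 1-(benzyloxy)-3-bromo-5-methylbenzene | Cc1cc(Br)cc(OCc2ccccc2)c1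
F2 | step 12 | 4-(benzyloxy)-2-bromo-6-methylbenzaldehyde | Cc1cc(OCc2ccccc2)cc(Br)c1C=O
F3 | step 12 | 4-(benzyloxy)-2-bromo-6-methylbenzoic acid | Cc1cc(OCc2ccccc2)cc(Br)c1C(=O)O
F4 | step 12 | 4-formyl-2,2,6-trimethyl-1,3-benzodioxol-5-yl 4-(benzyloxy)-2-bromo-6-methylbenzoate | Cc1cc(OCc2ccccc2)cc(Br)c1C(=O)Oc1c(C)cc2OC(C)(C)Oc2c1C=O
F5 | step 12 | 4-(formyloxy)-2,2,6-trimethyl-1,3-benzodioxol-5-yl 4-(benzyloxy)-2-bromo-6-methylbenzoate | Cc1cc(OCc2ccccc2)cc(Br)c1C(=O)Oc1c(C)cc2OC(C)(C)Oc2c1OC=O
F6 | step 12 | 4-hydroxy-2,2,6-trimethyl-1,3-benzodioxol-5-yl 4-(benzyloxy)-2-bromo-6-methylbenzoate | Cc1cc(OCc2ccccc2)cc(Br)c1C(=O)Oc1c(C)cc2OC(C)(C)Oc2c1O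
F7 | step 12 | 3-(benzyloxy)-6,7-(isopropylidenedioxy)-1,9-dimethyl-11H-dibenzo[b,e][1,4]dioxepin-11-one | Cc1cc(OCc2ccccc2)cc2c1C(=O)Oc1c(C)cc3c(c1O2)OC(C)(C)O3
F8 | step 14 | tris(3-methylbut-2-enoate) of 24 | Cc1cc(OC(=O)C=C(C)C)c(C=O)c2c1C(=O)Oc1c(C)cc(OC(=O)C=C(C)C)c(OC(=O)C=C(C)C)c1O2
F9 | step 14 | bis(3-methylbut-2-enoate) of 26 | Cc1cc(OC(=O)C=C(C)C)c(C=O)c2c1C(=O)Oc1c(C)c3c(c(OC(=O)C=C(C)C)c1O2)OC(C)(C)CC3=O
F10 | step 11 | 2,2,6-trimethyl-1,3-benzodioxole-4,5-diol | Cc1cc2OC(C)(C)Oc2c(O)c1O
F11 | step 11 | 4-[(tert-butyldimethylsilyl)oxy]-2,2,6-trimethyl-1,3-benzodioxol-5-ol | Cc1cc2OC(C)(C)Oc2c(O[Si](C)(C)C(C)(C)C)c1O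
F12 | step 11 | 4-[(tert-butyldimethylsilyl)oxy]-2,2,6-trimethyl-1,3-benzodioxol-5-yl 4-(benzyloxy)-2-[(4-chlorophenyl)sulfonyloxy]-3-iodo-6-methylbenzoate | Cc1cc(OCc2ccccc2)c(I)c(OS(=O)(=O)c2ccc(Cl)cc2)c1C(=O)Oc1c(C)cc2OC(C)(C)Oc2c1O[Si](C)(C)C(C)(C)C
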